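**Plan**
- Retrosynthesis: the ring B phenol is masked as a methoxymethyl (MOM) ether, then ring C is cut at O1–C8a and C4–C4a in one operation.
- Enabling feature: both bonds end on the adjacent ring A carbons C8a and C4a, so ring A can enter as the 3,5-dimethoxy-6-prenyl aryne. O1–C2–C3–C4 and ring B enter as a 3-aryl-3-silyloxypropanoate.
- Forward: 3,5-dimethoxyphenol is ortho-silylated and ortho-prenylated under carbamate direction and converted into the silyl triflate. The ring B methyl ketone is homologated to the beta-keto ester, reduced and O-silylated.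
- Ring C is the only ring formed (aryne annulation); MOM removal ends the route.
- Stereochemistry: C2 (S) is set by asymmetric transfer hydrogenation of the beta-keto ester, and its C–O bond is never broken afterwards.

Key step: step 9

Remark: C2 is read from the SMILES as S (flavanone numbering). 1-(3-Hydroxy-4-methoxyphenyl)ethanone, the methyl ketone analogue of isovanillin, is taken as the commercial ring B starting material.

**Route**

Step 1
Reactants: 1 3,5-dimethoxyphenol
Product: 2 3,5-dimethoxyphenyl N-isopropylcarbamate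
Conditions: i-PrNCO, Et3N (cat.), CH2Cl2, rt
Reagents that add atoms: isopropyl isocyanate, CC(C)N=C=O
Why: Base-catalysed addition of the phenol O–H to the isocyanate (carbamoylation) should give the secondary carbamate, which directs both ortho-metalations and is later removable under mild base.

Step 2
Reactants: 2 3,5-dimethoxyphenyl N-isopropylcarbamate
Product: 6 3,5-dimethoxy-2-(trimethylsilyl)phenyl N-isopropylcarbamate, via N-silyl carbamate 3 (not isolated), via aryllithium 4 (not isolated), via N-silyl arylsilane 5 (not isolated)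
Conditions: TBSOTf, TMEDA, Et2O, 0 °C to rt; n-BuLi, TMEDA, −78 °C; TMSCl, −78 °C to rt; cold aq. NaHSO4
Reagents that add atoms: chlorotrimethylsilane, C[Si](C)(C)Cl; tert-butyldimethylsilyl triflate (transient N-silyl group only, lost on work-up), CC(C)(C)[Si](C)(C)OS(=O)(=O)C(F)(F)F
Why: Directed ortho-metalation: in situ N-silylation masks the N–H, the O-carbamate (the strongest director, reinforced by the flanking methoxy group) should steer lithiation to C2 and not to C4 between the two methoxy groups, TMSCl traps the aryllithium, and the N–Si bond is hydrolysed on work-up.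

Step 3
Reactants: 6 3,5-dimethoxy-2-(trimethylsilyl)phenyl N-isopropylcarbamate; 7 prenyl bromide (1-bromo-3-methylbut-2-ene)
Product: 11 3,5-dimethoxy-2-(3-methylbut-2-en-1-yl)-6-(trimethylsilyl)phenyl N-isopropylcarbamate, via N-silyl carbamate 8 (not isolated), via aryllithium 9 (not isolated), via N-silyl prenylarene 10 (not isolated)
Conditions: TBSOTf, TMEDA, Et2O, 0 °C to rt; n-BuLi, TMEDA, −78 °C; CuBr·SMe2 (10 mol %), prenyl bromide, −78 to 0 °C; cold aq. NaHSO4
Reagents that add atoms: prenyl bromide (compound 7), CC(C)=CCBr; tert-butyldimethylsilyl triflate (transient N-silyl group only, lost on work-up), CC(C)(C)[Si](C)(C)OS(=O)(=O)C(F)(F)F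
Why: A second directed ortho-metalation at the only remaining carbamate-ortho position (C6), followed by copper-catalysed allylic substitution at the primary carbon of prenyl bromide, should install the prenyl group; silylation comes first so that no benzylic-allylic CH2 competes for the base.

Step 4
Reactants: 11 3,5-dimethoxy-2-(3-methylbut-2-en-1-yl)-6-(trimethylsilyl)phenyl N-isopropylcarbamate
Product: 13 3,5-dimethoxy-2-(3-methylbut-2-en-1-yl)-6-(trimethylsilyl)phenyl trifluoromethanesulfonate, via silylphenol 12 (not isolated)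
Conditions: DBU, Et2NH, MeCN, 40 °C; then PhNTf2, rt
Reagents that add atoms: N-phenylbis(trifluoromethanesulfonimide), O=S(=O)(N(c1ccccc1)S(=O)(=O)C(F)(F)F)C(F)(F)F
Why: E1cB cleavage of the secondary carbamate (N–H removal, loss of aryloxide, Et2NH traps the isocyanate) and O-sulfonylation of the released phenoxide in the same flask is the standard conversion of an ortho-silylaryl carbamate into a fluoride-triggered aryne precursor.

Step 5
Reactants: 14 1-(3-hydroxy-4-methoxyphenyl)ethanone
Product: 15 1-[4-methoxy-3-(methoxymethoxy)phenyl]ethanone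
Conditions: MOMCl, i-Pr2NEt, CH2Cl2, 0 °C to rt
Reagents that add atoms: chloromethyl methyl ether, COCCl
Why: O-alkylation of the phenol gives a MOM acetal that is stable to base, hydride transfer and fluoride and is removed at the end by mild acid.

Step 6
Reactants: 15 1-[4-methoxy-3-(methoxymethoxy)phenyl]ethanone
Product: 16 methyl 3-[4-methoxy-3-(methoxymethoxy)phenyl]-3-oxopropanoate
Conditions: NaH, (MeO)2CO, THF, reflux; AcOH quench
Reagents that add atoms: dimethyl carbonate, COC(=O)OC
Why: Crossed Claisen condensation of the ketone enolate with dimethyl carbonate, driven by deprotonation of the beta-keto ester formed, should give the aroylacetate.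

Step 7
Reactants: 16 methyl 3-[4-methoxy-3-(methoxymethoxy)phenyl]-3-oxopropanoate
Product: 17 methyl (3S)-3-hydroxy-3-[4-methoxy-3-(methoxymethoxy)phenyl]propanoate
Conditions: RuCl[(S,S)-TsDPEN](p-cymene) (1 mol %), HCO2H/Et3N (5:2), 40 °C
Reagents that add atoms: none
Why: Noyori–Ikariya asymmetric transfer hydrogenation of the aryl ketone: the (S,S)-TsDPEN ruthenium hydride should deliver hydride to the Re face, as with acetophenone-type ketones, and so set the S carbinol centre that becomes C2.

Step 8
Reactants: 17 methyl (3S)-3-hydroxy-3-[4-methoxy-3-(methoxymethoxy)phenyl]propanoate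
Product: 18 methyl (3S)-3-[4-methoxy-3-(methoxymethoxy)phenyl]-3-(trimethylsilyloxy)propanoate
Conditions: TMSCl, imidazole, CH2Cl2, 0 °C
Reagents that add atoms: chlorotrimethylsilane, C[Si](C)(C)Cl
Why: Silylation of the secondary alcohol gives a latent alkoxide that fluoride can release in the key step without any O–H proton in the flask.

Step 9
Reactants: 13 3,5-dimethoxy-2-(3-methylbut-2-en-1-yl)-6-(trimethylsilyl)phenyl trifluoromethanesulfonate; 18 methyl (3S)-3-[4-methoxy-3-(methoxymethoxy)phenyl]-3-(trimethylsilyloxy)propanoate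
Product: 21 (2S)-5,7-dimethoxy-2-[4-methoxy-3-(methoxymethoxy)phenyl]-8-(3-methylbut-2-en-1-yl)chroman-4-one, via aryne 19 (not isolated), via cesium alkoxide 20 (not isolated)
Conditions: 13 (1.5 equiv), CsF (4 equiv), 18-crown-6, THF, 0 °C to rt; pH 7 buffer at 0 °C
Reagents that add atoms: none
Why: Proposed new method: fluoride removes the aryl SiMe3 group of 13 and triflate leaves to give aryne 19, while fluoride also unmasks alkoxide 20 from 18 under aprotic conditions; 20 adds to the aryne carbon that becomes C8a, and the resulting C4a aryl anion attacks the ester carbonyl and expels methoxide, so O1–C8a and C4–C4a form in one operation. The closest known reactions are the fluoride-induced annulation of arynes with methyl salicylates to xanthones (aryne addition, then intramolecular acyl transfer) and the O-arylation of aliphatic alcohols by arynes. Ring C closes by 6-exo-trig attack of the aryl anion on the ester carbon. No stereocentre is created: C2 comes from 18 with its C–O bond untouched, so the S configuration should be retained provided the basic mixture is quenched cold before the flavanone can ring-open. The step needs regioselective addition across the unsymmetrical aryne; the C5 methoxy group should secure this by distorting the aryne towards attack at the remote carbon (C8a) and stabilising the charge at C4a inductively, against the smaller steric bias of the C8 prenyl group. It also needs acyl transfer to outrun protonation of the aryl anion, which the silyl-masked alkoxide is meant to ensure.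

Step 10
Reactants: 21 (2S)-5,7-dimethoxy-2-[4-methoxy-3-(methoxymethoxy)phenyl]-8-(3-methylbut-2-en-1-yl)chroman-4-one
Product: 22 (2S)-2-(3-hydroxy-4-methoxyphenyl)-5,7-dimethoxy-8-(3-methylbut-2-en-1-yl)chroman-4-one (CNP0403319.1)
Conditions: conc. HCl (cat.), MeOH, rt to 40 °C
Reagents that add atoms: none
Why: Acid-catalysed acetal exchange with methanol should free the ring B phenol; C2 is not epimerised by acid, and the prenyl group has no free ortho phenol that could close a chroman.

**Compound list**

1 | 3,5-dimethoxyphenol | COc1cc(O)cc(OC)c1 | starting material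
2 | 3,5-dimethoxyphenyl N-isopropylcarbamate | COc1cc(OC)cc(OC(=O)NC(C)C)c1 | intermediate
3 | 3,5-dimethoxyphenyl N-(tert-butyldimethylsilyl)-N-isopropylcarbamate | COc1cc(OC)cc(OC(=O)N(C(C)C)[Si](C)(C)C(C)(C)C)c1 | intermediate
4 | 2-lithio derivative of 3 (lithium at C2, between the carbamate and a methoxy group) | [Li]c1c(OC)cc(OC)cc1OC(=O)N(C(C)C)[Si](C)(C)C(C)(C)C | intermediate
5 | 3,5-dimethoxy-2-(trimethylsilyl)phenyl N-(tert-butyldimethylsilyl)-N-isopropylcarbamate | C[Si](C)(C)c1c(OC)cc(OC)cc1OC(=O)N(C(C)C)[Si](C)(C)C(C)(C)C | intermediate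
6 | 3,5-dimethoxy-2-(trimethylsilyl)phenyl N-isopropylcarbamate | COc1cc(OC)c([Si](C)(C)C)c(OC(=O)NC(C)C)c1 | intermediate
7 | prenyl bromide (1-bromo-3-methylbut-2-ene) | CC(C)=CCBr | starting material
8 | 3,5-dimethoxy-2-(trimethylsilyl)phenyl N-(tert-butyldimethylsilyl)-N-isopropylcarbamate (N-silylated 6) | COc1cc(OC)c([Si](C)(C)C)c(OC(=O)N(C(C)C)[Si](C)(C)C(C)(C)C)c1 | intermediate
9 | 6-lithio derivative of 8 | COc1cc(OC)c([Si](C)(C)C)c(OC(=O)N(C(C)C)[Si](C)(C)C(C)(C)C)c1[Li] | intermediate
10 | 3,5-dimethoxy-2-(3-methylbut-2-en-1-yl)-6-(trimethylsilyl)phenyl N-(tert-butyldimethylsilyl)-N-isopropylcarbamate | COc1cc(OC)c([Si](C)(C)C)c(OC(=O)N(C(C)C)[Si](C)(C)C(C)(C)C)c1CC=C(C)C | intermediate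
11 | 3,5-dimethoxy-2-(3-methylbut-2-en-1-yl)-6-(trimethylsilyl)phenyl N-isopropylcarbamate | COc1cc(OC)c([Si](C)(C)C)c(OC(=O)NC(C)C)c1CC=C(C)C | intermediate
12 | 3,5-dimethoxy-2-(3-methylbut-2-en-1-yl)-6-(trimethylsilyl)phenol (present as its DBU-H phenoxide) | COc1cc(OC)c([Si](C)(C)C)c(O)c1CC=C(C)C | intermediate
13 | 3,5-dimethoxy-2-(3-methylbut-2-en-1-yl)-6-(trimethylsilyl)phenyl trifluoromethanesulfonate | COc1cc(OC)c([Si](C)(C)C)c(OS(=O)(=O)C(F)(F)F)c1CC=C(C)C | intermediate
14 | 1-(3-hydroxy-4-methoxyphenyl)ethanone | COc1ccc(C(C)=O)cc1O | starting material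
15 | 1-[4-methoxy-3-(methoxymethoxy)phenyl]ethanone | COc1ccc(C(C)=O)cc1OCOC | intermediate
16 | methyl 3-[4-methoxy-3-(methoxymethoxy)phenyl]-3-oxopropanoate | COc1ccc(C(=O)CC(=O)OC)cc1OCOC | intermediate
17 | methyl (3S)-3-hydroxy-3-[4-methoxy-3-(methoxymethoxy)phenyl]propanoate | COc1ccc([C@@H](O)CC(=O)OC)cc1OCOC | intermediate
18 | methyl (3S)-3-[4-methoxy-3-(methoxymethoxy)phenyl]-3-(trimethylsilyloxy)propanoate | COc1ccc([C@@H](O[Si](C)(C)C)CC(=O)OC)cc1OCOC | intermediate
19 | 3,5-dimethoxy-6-(3-methylbut-2-en-1-yl)benzyne (1,2-didehydrobenzene) | COC1=CC(OC)=C(CC=C(C)C)C#C1 | intermediate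
20 | cesium (1S)-3-methoxy-1-[4-methoxy-3-(methoxymethoxy)phenyl]-3-oxopropan-1-olate | [Cs+].COc1ccc([C@@H]([O-])CC(=O)OC)cc1OCOC | intermediate
21 | (2S)-5,7-dimethoxy-2-[4-methoxy-3-(methoxymethoxy)phenyl]-8-(3-methylbut-2-en-1-yl)chroman-4-one | COc1ccc([C@@H]2CC(=O)c3c(OC)cc(OC)c(CC=C(C)C)c3O2)cc1OCOC | intermediate
22 | (2S)-2-(3-hydroxy-4-methoxyphenyl)-5,7-dimethoxy-8-(3-methylbut-2-en-1-yl)chroman-4-one | COc1ccc([C@@H]2CC(=O)c3c(OC)cc(OC)c(CC=C(C)C)c3O2)cc1O | target

**Step count and risks**

Total steps: 10. Longest linear sequence: 6 steps (steps 1–4, 9, 10, or equally steps 5–8, 9, 10).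

Steps most likely to fail:

1. Step 9 (new method). Several things may go wrong:
   - the aryl anion may be protonated before acyl transfer, leaving the open aryl ether;
   - it may abstract a C3 proton and trigger beta-elimination of the aryloxide;
   - the alkoxide may attack the aryne carbon next to the methoxy group;
   - the basic medium may open the flavanone and erode the C2 configuration.

   Fallback by known chemistry, setting out from 17 (a racemic or enantio-impure batch serves equally) and 13: NaOMe in MeOH at reflux should dehydrate 17 to methyl (E)-3-[4-methoxy-3-(methoxymethoxy)phenyl]prop-2-enoate F1. Aqueous NaOH should then give (E)-3-[4-methoxy-3-(methoxymethoxy)phenyl]prop-2-enoic acid F2. F2 and 13 with CsF in THF at 100–125 °C (sealed) should undergo the known insertion of the aryne into the C–O bond of the carboxylic acid to give (E)-1-[2-hydroxy-4,6-dimethoxy-3-(3-methylbut-2-en-1-yl)phenyl]-3-[4-methoxy-3-(methoxymethoxy)phenyl]prop-2-en-1-one F3. F3 should close by oxa-Michael addition under the same basic conditions (NaOAc, EtOH, reflux if needed) to racemic 5,7-dimethoxy-2-[4-methoxy-3-(methoxymethoxy)phenyl]-8-(3-methylbut-2-en-1-yl)chroman-4-one F4. Preparative HPLC on a chiral stationary phase would return the S enantiomer, which is 21; the R enantiomer can be recycled by base-induced racemisation. This fallback relies on the same regiochemistry of aryne addition.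

2. Step 3. Prenyl transfer may be unselective (attack at the tertiary allyl terminus giving the 1,1-dimethylallyl isomer), or the ortho-metalated carbamate may undergo carbamoyl migration on warming.

   Fallback setting out from 6: the same N-silylation and lithiation (through 8 and 9) is quenched with allyl bromide and CuBr·SMe2 (cat.), for which both allyl termini give the same product. This should give 2-allyl-3,5-dimethoxy-6-(trimethylsilyl)phenyl N-(tert-butyldimethylsilyl)-N-isopropylcarbamate F5 in the flask and, after cold aq. NaHSO4, 2-allyl-3,5-dimethoxy-6-(trimethylsilyl)phenyl N-isopropylcarbamate F6. Olefin cross-metathesis of F6 with 2-methyl-2-butene (second-generation Grubbs catalyst, RuCl2(H2IMes)(PCy3)(=CHPh), CH2Cl2, 40 °C) should convert allyl into prenyl and rejoin the route at 11.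

3. Step 4. Sulfonylation of the phenoxide, flanked by SiMe3 and prenyl, may be slow, and the electron-rich aryl–silicon bond may be lost by protodesilylation or silyl migration to oxygen during the one-pot sequence.

   Fallback setting out from 11: the carbamate is cleaved alone (DBU, Et2NH, MeCN, 40 °C) and phenol 12 is isolated after a neutral work-up. 12 with 1,1'-sulfonyldiimidazole and Cs2CO3 in THF should give 3,5-dimethoxy-2-(3-methylbut-2-en-1-yl)-6-(trimethylsilyl)phenyl 1H-imidazole-1-sulfonate F7, a known class of fluoride-triggered aryne precursor made without triflating agents. F7 takes the place of 13 under the conditions of step 9 and the route is rejoined at 21.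

Further compounds
F1 | step 9 | methyl (E)-3-[4-methoxy-3-(methoxymethoxy)phenyl]prop-2-enoate | COC(=O)/C=C/c1ccc(OC)c(OCOC)c1
F2 | step 9 | (E)-3-[4-methoxy-3-(methoxymethoxy)phenyl]prop-2-enoic acid | OC(=O)/C=C/c1ccc(OC)c(OCOC)c1
F3 | step 9 | (E)-1-[2-hydroxy-4,6-dimethoxy-3-(3-methylbut-2-en-1-yl)phenyl]-3-[4-methoxy-3-(methoxymethoxy)phenyl]prop-2-en-1-one | COc1ccc(/C=C/C(=O)c2c(OC)cc(OC)c(CC=C(C)C)c2O)cc1OCOC
F4 | step 9 | racemic 5,7-dimethoxy-2-[4-methoxy-3-(methoxymethoxy)phenyl]-8-(3-methylbut-2-en-1-yl)chroman-4-one | COc1ccc(C2CC(=O)c3c(OC)cc(OC)c(CC=C(C)C)c3O2)cc1OCOC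
F5 | step 3 | 2-allyl-3,5-dimethoxy-6-(trimethylsilyl)phenyl N-(tert-butyldimethylsilyl)-N-isopropylcarbamate | COc1cc(OC)c([Si](C)(C)C)c(OC(=O)N(C(C)C)[Si](C)(C)C(C)(C)C)c1CC=C
F6 | step 3 | 2-allyl-3,5-dimethoxy-6-(trimethylsilyl)phenyl N-isopropylcarbamate | COc1cc(OC)c([Si](C)(C)C)c(OC(=O)NC(C)C)c1CC=C
F7 | step 4 | 3,5-dimethoxy-2-(3-methylbut-2-en-1-yl)-6-(trimethylsilyl)phenyl 1H-imidazole-1-sulfonate | COc1cc(OC)c([Si](C)(C)C)c(OS(=O)(=O)n2ccnc2)c1CC=C(C)C
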